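**Retrosynthetic overview**
1. Andrographolide (1) supplies rings A and B and the stereocentres C4, C5, C9 and C10; no ring is formed in the route.
2. Side chain: the C12–C13 bond is made by a visible-light nickel/iridium deoxygenative coupling of a C12 alcohol (permanganate cleavage of the lactone alkene, then reduction) with the E enol triflate of tert-butyl acetoacetate.
3. Ring B: the Δ7 alkene comes from the native exocyclic 8(17) alkene by hydrogen-atom-transfer isomerisation.
4. Ring A: the 2β,3β-diacetate comes from the 3-ketone (enolate hydroxylation at C2, then equatorial hydride delivery at C3); the ketone comes from the native 3α-alcohol.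
5. End game: C19 silyl ether to aldehyde, tert-butyl ester to acid.

Assumption: labdane numbering is used; α is the face of the C10 methyl (C20) and of C19, β the face of H5, H9 and the C18 methyl (5β-H, 9β-H, 10α-CH3, the ent-labdane series of both andrographolide and the target); reagents not made in the route are bought.

**Step 1**
Reactants: 1 andrographolide
Product: 2 19-O-(tert-butyldimethylsilyl)andrographolide
Conditions: TBSCl (1.2 equiv), pyridine, rt
Reagents that add atoms: tert-butyldimethylsilyl chloride, CC(C)(C)[Si](C)(C)Cl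
Why: Selective silyl ether formation, in which the primary C19 hydroxyl reacts much faster than the secondary C3 and C14 hydroxyls (a known selective derivatisation of andrographolide) and no stereocentre is touched.

**Step 2**
Reactants: 2 19-O-(tert-butyldimethylsilyl)andrographolide
Product: 3 19-(tert-butyldimethylsilyloxy)-3α-hydroxy-13,14,15,16-tetranorlabd-8(17)-en-12-al
Conditions: KMnO4 (2 equiv), MgSO4, THF/H2O, 0 °C
Reagents that add atoms: potassium permanganate, [K+].[O-][Mn](=O)(=O)=O
Why: Permanganate oxidative alkene cleavage, in which MnO4− attacks the electron-poor conjugated C12=C13 bond of the alkylidene lactone much faster than the hindered isolated C8=C17 bond (precedented on 3,19-protected andrographolide) and C9, not α to the new aldehyde, keeps its configuration.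

**Step 3**
Reactants: 3 19-(tert-butyldimethylsilyloxy)-3α-hydroxy-13,14,15,16-tetranorlabd-8(17)-en-12-al
Product: 4 19-(tert-butyldimethylsilyloxy)-13,14,15,16-tetranorlabd-8(17)-ene-3α,12-diol
Conditions: NaBH4, MeOH, 0 °C
Reagents that add atoms: none
Why: Borohydride reduction of the aldehyde to the primary C12 alcohol, with nothing else in 3 reducible and no stereocentre formed.

**Step 4**
Reactants: 5 tert-butyl acetoacetate
Product: 6 tert-butyl (E)-3-(trifluoromethylsulfonyloxy)but-2-enoate
Conditions: Tf2O, 25% aq. Me4NOH, hexanes, 5 °C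
Reagents that add atoms: trifluoromethanesulfonic anhydride, FC(F)(F)S(=O)(=O)OS(=O)(=O)C(F)(F)F
Why: Enolate O-sulfonylation, in which the non-chelated tetramethylammonium enolate of the β-keto ester is triflated in its E form (triflate trans to the ester), whereas a chelated lithium enolate would give Z.

**Step 5**
Reactants: 4 19-(tert-butyldimethylsilyloxy)-13,14,15,16-tetranorlabd-8(17)-ene-3α,12-diol, 6 tert-butyl (E)-3-(trifluoromethylsulfonyloxy)but-2-enoate, 7 5,7-di-tert-butyl-3-phenyl-1,3-benzoxazol-3-ium tetrafluoroborate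
Product: 9 tert-butyl (13E)-19-(tert-butyldimethylsilyloxy)-3α-hydroxylabda-8(17),13-dien-15-oate, via benzoxazoline ether 8 (not isolated)
Conditions: 7 (1.05 equiv), pyridine, t-BuOMe, rt, 20 min; then 6 (2 equiv), [Ir(ppy)2(dtbbpy)]PF6 (2 mol%), NiBr2(dtbbpy) (8 mol%), quinuclidine, DMA, 450 nm LEDs, rt (ppy = 2-phenylpyridinate, dtbbpy = 4,4′-di-tert-butyl-2,2′-bipyridine)
Reagents that add atoms: none
Why: Proposed new method: a nickel/iridium metallaphotoredox deoxygenative C(sp3)–C(sp2) coupling of a benzoxazolium-activated primary alcohol with a β-(triflyloxy)enoate, an electrophile class not yet shown in this manifold, in which the unhindered primary C12 hydroxyl (not the hindered 3-OH) condenses with 7, the excited iridium photocatalyst oxidises the N-aryl aminal 8, deprotonation and β-scission release the primary C12 radical and the benzoxazolone, zerovalent nickel inserts into the C–OTf bond of the electron-poor enol triflate, and radical capture followed by reductive elimination forms C12–C13 with retention of the E geometry and no new stereocentre, the closest known reaction being the deoxygenative arylation of alcohols with aryl halides under the same dual catalysis, together with nickel-catalysed alkyl–alkenyl triflate cross-electrophile coupling.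

**Step 6**
Reactants: 9 tert-butyl (13E)-19-(tert-butyldimethylsilyloxy)-3α-hydroxylabda-8(17),13-dien-15-oate
Product: 10 tert-butyl (13E)-19-(tert-butyldimethylsilyloxy)-3α-hydroxylabda-7,13-dien-15-oate
Conditions: Co(salen)Cl (3 mol%; salen = N,N′-bis(3,5-di-tert-butylsalicylidene)ethane-1,2-diamine dianion, achiral), PhSiH3 (6 mol%), benzene, rt
Reagents that add atoms: none
Why: Metal-hydride hydrogen-atom-transfer alkene isomerisation, in which the cobalt hydride gives H• to C17, the tertiary C8 radical loses the accessible C7–H and not the hindered C9–H next to quaternary C10, and the resulting trisubstituted Δ7 alkene is not re-activated while the enoate and C9 stay untouched.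

**Step 7**
Reactants: 10 tert-butyl (13E)-19-(tert-butyldimethylsilyloxy)-3α-hydroxylabda-7,13-dien-15-oate
Product: 11 tert-butyl (13E)-19-(tert-butyldimethylsilyloxy)-3-oxolabda-7,13-dien-15-oate
Conditions: Dess–Martin periodinane, NaHCO3, CH2Cl2, rt
Reagents that add atoms: none
Why: Dess–Martin oxidation of the hindered secondary alcohol under buffered neutral conditions that spare the silyl ether, both alkenes and the ester, deliberately erasing C3 so that it can be reset in step 9.

**Step 8**
Reactants: 11 tert-butyl (13E)-19-(tert-butyldimethylsilyloxy)-3-oxolabda-7,13-dien-15-oate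
Product: 13 tert-butyl (13E)-19-(tert-butyldimethylsilyloxy)-2β-hydroxy-3-oxolabda-7,13-dien-15-oate, via lithium enolate 12 (not isolated)
Conditions: LiN(SiMe3)2 (1.1 equiv), THF, −78 °C; MoO5·pyridine·HMPA (1.5 equiv), −78 → −25 °C; aq. Na2SO3
Reagents that add atoms: oxodiperoxymolybdenum(pyridine)(hexamethylphosphoric triamide) (MoOPH), O=[Mo]12(OO1)OO2.c1ccncc1.CN(C)P(=O)(N(C)C)N(C)C
Why: Enolate hydroxylation with the Vedejs reagent, in which the ketone can enolise only towards C2 (C4 is quaternary) and is deprotonated in preference to the tert-butyl enoate, and the peroxide attacks the β face, away from the axial C20 methyl and the axial C19 CH2OTBS, to set the equatorial 2β-hydroxyl.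

**Step 9**
Reactants: 13 tert-butyl (13E)-19-(tert-butyldimethylsilyloxy)-2β-hydroxy-3-oxolabda-7,13-dien-15-oate
Product: 15 tert-butyl (13E)-2β,3β-diacetoxy-19-(tert-butyldimethylsilyloxy)labda-7,13-dien-15-oate, via dilithium diolate 14 (not isolated)
Conditions: Li[HB(s-Bu)3] (2.5 equiv), THF, −78 °C; then Ac2O, DMAP, −78 °C → rt
Reagents that add atoms: acetic anhydride, CC(=O)OC(C)=O
Why: Sterically controlled ketone reduction followed by in-flask acetylation, in which the bulky tri-sec-butylborohydride avoids the axial β approach (1,3-diaxial H1 and H5) and delivers hydride equatorially from the α side to set the axial 3β-oxygen cis to the 2β-oxygen (the usual outcome for 4,4-disubstituted 3-ketones and 2-oxygenated cyclohexanones), and both lithium alkoxides are then acetylated.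

**Step 10**
Reactants: 15 tert-butyl (13E)-2β,3β-diacetoxy-19-(tert-butyldimethylsilyloxy)labda-7,13-dien-15-oate
Product: 16 tert-butyl (13E)-2β,3β-diacetoxy-19-hydroxylabda-7,13-dien-15-oate
Conditions: HF·pyridine, pyridine, THF, 0 °C → rt
Reagents that add atoms: none
Why: Fluoride desilylation with buffered HF·pyridine removes the primary silyl ether without touching acetates, tert-butyl ester or alkenes, and the freed C19 hydroxyl is anti to the axial 3β-acetate so no acyl migration can occur.

**Step 11**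
Reactants: 16 tert-butyl (13E)-2β,3β-diacetoxy-19-hydroxylabda-7,13-dien-15-oate
Product: 17 tert-butyl (13E)-2β,3β-diacetoxy-19-oxolabda-7,13-dien-15-oate
Conditions: Dess–Martin periodinane, NaHCO3, CH2Cl2, rt
Reagents that add atoms: none
Why: Dess–Martin oxidation of the neopentyl primary alcohol gives the C19 aldehyde, which cannot epimerise because C4 is quaternary.

**Step 12**
Reactants: 17 tert-butyl (13E)-2β,3β-diacetoxy-19-oxolabda-7,13-dien-15-oate
Product: 19 (13E)-2β,3β-diacetoxy-19-oxolabda-7,13-dien-15-oic acid (target CNP0273594.1), via trimethylsilyl ester 18 (not isolated)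
Conditions: TMSOTf, 2,6-lutidine, CH2Cl2, 0 °C → rt; then H2O
Reagents that add atoms: none
Why: Silyl-triflate-mediated tert-butyl ester cleavage, in which TMSOTf silylates the ester carbonyl, isobutene is lost to give the silyl ester and mild aqueous work-up hydrolyses it to the acid, conditions that leave the acetates, the non-enolisable aldehyde and both alkenes (E geometry) intact, unlike aqueous base or strong protic acid.

**Compound list**
1 | andrographolide [3α,14,19-trihydroxylabda-8(17),12E-dien-16,15-olide, 5β,9β,10α series] | C[C@@]12CC[C@H]([C@@]([C@H]1CCC(=C)[C@H]2C/C=C/3\[C@@H](COC3=O)O)(C)CO)O | starting material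
2 | 19-O-(tert-butyldimethylsilyl)andrographolide | C[C@@]12CC[C@H]([C@@]([C@H]1CCC(=C)[C@H]2C/C=C/3\[C@@H](COC3=O)O)(C)CO[Si](C)(C)C(C)(C)C)O | intermediate
3 | 19-(tert-butyldimethylsilyloxy)-3α-hydroxy-13,14,15,16-tetranorlabd-8(17)-en-12-al | C1C[C@@]2(C)[C@H](CC=O)C(=C)CC[C@@H]2[C@](C)(CO[Si](C)(C)C(C)(C)C)[C@@H]1O | intermediate
4 | 19-(tert-butyldimethylsilyloxy)-13,14,15,16-tetranorlabd-8(17)-ene-3α,12-diol | C1C[C@@]2(C)[C@H](CCO)C(=C)CC[C@@H]2[C@](C)(CO[Si](C)(C)C(C)(C)C)[C@@H]1O | intermediate
5 | tert-butyl acetoacetate | CC(=O)CC(=O)OC(C)(C)C | starting material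
6 | tert-butyl (E)-3-(trifluoromethylsulfonyloxy)but-2-enoate | C/C(OS(=O)(=O)C(F)(F)F)=C\C(=O)OC(C)(C)C | intermediate
7 | 5,7-di-tert-butyl-3-phenyl-1,3-benzoxazol-3-ium tetrafluoroborate | CC(C)(C)c1cc2c(c(c1)C(C)(C)C)oc[n+]2-c1ccccc1.F[B-](F)(F)F | starting material
8 | 12-O-(5,7-di-tert-butyl-3-phenyl-2,3-dihydro-1,3-benzoxazol-2-yl) ether of 4 (both epimers at the acetal carbon) | C1C[C@@]2(C)[C@H](CCOC3Oc4c(cc(cc4C(C)(C)C)C(C)(C)C)N3c3ccccc3)C(=C)CC[C@@H]2[C@](C)(CO[Si](C)(C)C(C)(C)C)[C@@H]1O | intermediate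
9 | tert-butyl (13E)-19-(tert-butyldimethylsilyloxy)-3α-hydroxylabda-8(17),13-dien-15-oate | C1C[C@@]2(C)[C@H](CC/C(C)=C/C(=O)OC(C)(C)C)C(=C)CC[C@@H]2[C@](C)(CO[Si](C)(C)C(C)(C)C)[C@@H]1O | intermediate
10 | tert-butyl (13E)-19-(tert-butyldimethylsilyloxy)-3α-hydroxylabda-7,13-dien-15-oate | C1C[C@@]2(C)[C@H](CC/C(C)=C/C(=O)OC(C)(C)C)C(C)=CC[C@@H]2[C@](C)(CO[Si](C)(C)C(C)(C)C)[C@@H]1O | intermediate
11 | tert-butyl (13E)-19-(tert-butyldimethylsilyloxy)-3-oxolabda-7,13-dien-15-oate | C1C[C@@]2(C)[C@H](CC/C(C)=C/C(=O)OC(C)(C)C)C(C)=CC[C@@H]2[C@](C)(CO[Si](C)(C)C(C)(C)C)C1=O | intermediate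
12 | lithium 2-en-3-olate of 11 | [Li+].[O-]C1=CC[C@@]2(C)[C@H](CC/C(C)=C/C(=O)OC(C)(C)C)C(C)=CC[C@@H]2[C@]1(C)CO[Si](C)(C)C(C)(C)C | intermediate
13 | tert-butyl (13E)-19-(tert-butyldimethylsilyloxy)-2β-hydroxy-3-oxolabda-7,13-dien-15-oate | O[C@H]1C[C@@]2(C)[C@H](CC/C(C)=C/C(=O)OC(C)(C)C)C(C)=CC[C@@H]2[C@](C)(CO[Si](C)(C)C(C)(C)C)C1=O | intermediate
14 | dilithium 2β,3β-diolate of tert-butyl (13E)-19-(tert-butyldimethylsilyloxy)labda-7,13-dien-15-oate | [Li+].[Li+].[O-][C@H]1C[C@@]2(C)[C@H](CC/C(C)=C/C(=O)OC(C)(C)C)C(C)=CC[C@@H]2[C@](C)(CO[Si](C)(C)C(C)(C)C)[C@H]1[O-] | intermediate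
15 | tert-butyl (13E)-2β,3β-diacetoxy-19-(tert-butyldimethylsilyloxy)labda-7,13-dien-15-oate | CC(=O)O[C@H]1C[C@@]2(C)[C@H](CC/C(C)=C/C(=O)OC(C)(C)C)C(C)=CC[C@@H]2[C@](C)(CO[Si](C)(C)C(C)(C)C)[C@H]1OC(C)=O | intermediate
16 | tert-butyl (13E)-2β,3β-diacetoxy-19-hydroxylabda-7,13-dien-15-oate | CC(=O)O[C@H]1C[C@@]2(C)[C@H](CC/C(C)=C/C(=O)OC(C)(C)C)C(C)=CC[C@@H]2[C@](C)(CO)[C@H]1OC(C)=O | intermediate
17 | tert-butyl (13E)-2β,3β-diacetoxy-19-oxolabda-7,13-dien-15-oate | CC(=O)O[C@H]1C[C@@]2(C)[C@H](CC/C(C)=C/C(=O)OC(C)(C)C)C(C)=CC[C@@H]2[C@](C)(C=O)[C@H]1OC(C)=O | intermediate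
18 | trimethylsilyl (13E)-2β,3β-diacetoxy-19-oxolabda-7,13-dien-15-oate | CC(=O)O[C@H]1C[C@@]2(C)[C@H](CC/C(C)=C/C(=O)O[Si](C)(C)C)C(C)=CC[C@@H]2[C@](C)(C=O)[C@H]1OC(C)=O | intermediate
19 | (13E)-2β,3β-diacetoxy-19-oxolabda-7,13-dien-15-oic acid (5β,9β,10α series; CNP0273594.1) | CC(=O)O[C@H]1C[C@@]2(C)[C@H](CC/C(C)=C/C(=O)O)C(C)=CC[C@@H]2[C@](C)(C=O)[C@H]1OC(C)=O | target

**Step count and risks**
Total step count: 12. Longest linear sequence: 11 steps (steps 1 to 3 and 5 to 12, from 1 to 19); step 4 is a one-step side branch.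

Step 5, the new coupling. The nickel capture of the C12 radical must outrun radical addition–elimination or amine attack on the enol triflate, either of which would erode the E geometry, and the 3-OH must stay unactivated. The fallback uses known chemistry and runs from 4 back to 9. An Appel reaction (I2, PPh3, imidazole, CH2Cl2, 0 °C) converts only the unhindered primary alcohol into 19-(tert-butyldimethylsilyloxy)-12-iodo-13,14,15,16-tetranorlabd-8(17)-en-3α-ol F1. The known nickel-catalysed reductive cross-electrophile coupling of alkyl iodides with alkenyl triflates (NiBr2(dme), 4,4′-di-tert-butyl-2,2′-bipyridine, Mn powder, DMA, rt) then joins F1 to enol triflate 6 with retention of the alkene geometry and tolerance of the free hydroxyl, giving 9.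

Step 6, the isomerisation. Some tetrasubstituted Δ8(9) alkene could form beside the Δ7 isomer. The fallback runs from 9 back to 10 and fixes the double-bond position by enolisation. Ozonolysis of only the electron-rich exocyclic alkene (O3, CH2Cl2/pyridine, −78 °C; Me2S; the enoate reacts far more slowly) gives tert-butyl (13E)-19-(tert-butyldimethylsilyloxy)-3α-hydroxy-8-oxo-17-norlabd-13-en-15-oate F2. Kinetic deprotonation at the C7 methylene rather than the C9 methine (KN(SiMe3)2, 2.1 equiv, THF, −78 °C; the first equivalent takes the 3-OH proton, and the hindered alkoxide is not triflated) and PhNTf2 give tert-butyl (13E)-19-(tert-butyldimethylsilyloxy)-3α-hydroxy-8-(trifluoromethylsulfonyloxy)-17-norlabda-7,13-dien-15-oate F3. Fe(acac)3-catalysed coupling with MeMgBr (THF/NMP, −30 °C) installs the C17 methyl and gives 10.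

Step 9, the hydride face at C3. The equatorial approach passes the axial CH2OTBS on C4, so some 3α-alcohol may form. The fallback runs from 13 back to 17 and replaces steric control by internal hydride delivery. Acetylation (Ac2O, pyridine, DMAP) gives tert-butyl (13E)-2β-acetoxy-19-(tert-butyldimethylsilyloxy)-3-oxolabda-7,13-dien-15-oate F4. HF·pyridine frees the C19 hydroxyl to give tert-butyl (13E)-2β-acetoxy-19-hydroxy-3-oxolabda-7,13-dien-15-oate F5. A Saksena–Evans reduction (Me4NBH(OAc)3, MeCN/AcOH, −20 °C) binds the axial α-CH2OH and delivers hydride to the α face of C3, giving tert-butyl (13E)-2β-acetoxy-3β,19-dihydroxylabda-7,13-dien-15-oate F6. TEMPO/PhI(OAc)2 oxidises only the primary alcohol to tert-butyl (13E)-2β-acetoxy-3β-hydroxy-19-oxolabda-7,13-dien-15-oate F7, and Ac2O/DMAP then gives 17.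

**Further compounds**
F1 | step 5 | 19-(tert-butyldimethylsilyloxy)-12-iodo-13,14,15,16-tetranorlabd-8(17)-en-3α-ol | C1C[C@@]2(C)[C@H](CCI)C(=C)CC[C@@H]2[C@](C)(CO[Si](C)(C)C(C)(C)C)[C@@H]1O
F2 | step 6 | tert-butyl (13E)-19-(tert-butyldimethylsilyloxy)-3α-hydroxy-8-oxo-17-norlabd-13-en-15-oate | C1C[C@@]2(C)[C@H](CC/C(C)=C/C(=O)OC(C)(C)C)C(=O)CC[C@@H]2[C@](C)(CO[Si](C)(C)C(C)(C)C)[C@@H]1O
F3 | step 6 | tert-butyl (13E)-19-(tert-butyldimethylsilyloxy)-3α-hydroxy-8-(trifluoromethylsulfonyloxy)-17-norlabda-7,13-dien-15-oate | C1C[C@@]2(C)[C@H](CC/C(C)=C/C(=O)OC(C)(C)C)C(OS(=O)(=O)C(F)(F)F)=CC[C@@H]2[C@](C)(CO[Si](C)(C)C(C)(C)C)[C@@H]1O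
F4 | step 9 | tert-butyl (13E)-2β-acetoxy-19-(tert-butyldimethylsilyloxy)-3-oxolabda-7,13-dien-15-oate | CC(=O)O[C@H]1C[C@@]2(C)[C@H](CC/C(C)=C/C(=O)OC(C)(C)C)C(C)=CC[C@@H]2[C@](C)(CO[Si](C)(C)C(C)(C)C)C1=O
F5 | step 9 | tert-butyl (13E)-2β-acetoxy-19-hydroxy-3-oxolabda-7,13-dien-15-oate | CC(=O)O[C@H]1C[C@@]2(C)[C@H](CC/C(C)=C/C(=O)OC(C)(C)C)C(C)=CC[C@@H]2[C@](C)(CO)C1=O
F6 | step 9 | tert-butyl (13E)-2β-acetoxy-3β,19-dihydroxylabda-7,13-dien-15-oate | CC(=O)O[C@H]1C[C@@]2(C)[C@H](CC/C(C)=C/C(=O)OC(C)(C)C)C(C)=CC[C@@H]2[C@](C)(CO)[C@H]1O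
F7 | step 9 | tert-butyl (13E)-2β-acetoxy-3β-hydroxy-19-oxolabda-7,13-dien-15-oate | CC(=O)O[C@H]1C[C@@]2(C)[C@H](CC/C(C)=C/C(=O)OC(C)(C)C)C(C)=CC[C@@H]2[C@](C)(C=O)[C@H]1O
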